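**Plan**

Ring A is the styryl-bearing pyranone (C3a, C4, O5, C6, C7, C7a), ring B the dihydrofuran (O1, C2, C3, C3a, C7a), ring C the 4-hydroxy-2-pyranone on C3.
Cuts: ring C is taken back to a C3 ester (3,5-dioxo ester, then acid chloride plus an acetoacetate dienolate equivalent). Ring B is cut at C2–C3. Then the O–CH2Ar ether bond, the C3a–CH2 bond and the styryl C=C are cut, which leads to 4-hydroxy-6-methyl-2-pyranone.
Enabling feature: C2 of ring B is a benzylic CH bound to O1 and to an electron-rich arene. It lies 1,5 to C3 once C3 is a diazoacetate carbon on C3a of ring A and O1 is the oxygen of a 4-(arylmethoxy) group.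
Forward: ring A is bought and receives the styryl arm, the C3a acetate and the benzylic ether. Ring B closes by carbenoid C–H insertion. Ring C is built last by acylation and lactonisation, and debenzylation ends the route.
Stereochemistry: C3 (S) comes from the chiral dirhodium carboxylate. C2 (S) comes from acid equilibration of the kinetic cis product to the trans isomer, with C3 as the fixed reference.

Key step: step 6

Assumption: Rh2(S-PTTL)4 is taken to induce the same sense as with 2-(benzyloxy)phenyl diazoacetates, giving the (2R,3S)-cis ester; if the pyranone reverses the sense, Rh2(R-PTTL)4 is used and nothing else changes.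

**Route**

Step 1
Reactants: 1 4-hydroxy-6-methyl-2H-pyran-2-one; 2 4-(benzyloxy)benzaldehyde
Product: 3 6-[2-(4-benzyloxyphenyl)-2-hydroxyethyl]-4-hydroxy-2H-pyran-2-one (racemic)
Conditions: LDA (2.3 equiv), THF, −78 °C; then 2, −78 → −30 °C; aq. HCl
Reagents that add atoms: none
Why: Double deprotonation gives the O4,C7-dianion, whose terminal carbanion is the most nucleophilic site and adds to the aldehyde in a vinylogous aldol addition; the carbinol centre is racemic and disappears in step 2.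

Step 2
Reactants: 3 6-[2-(4-benzyloxyphenyl)-2-hydroxyethyl]-4-hydroxy-2H-pyran-2-one
Product: 4 6-[(E)-2-(4-benzyloxyphenyl)ethenyl]-4-hydroxy-2H-pyran-2-one
Conditions: TsOH·H2O (10 mol%), 1,4-dioxane (high dilution), 90 °C
Reagents that add atoms: none
Why: Acid-catalysed E1 dehydration through the p-benzyloxy-stabilised benzylic cation should give the conjugated E-alkene as the thermodynamic product, and dilution holds back intermolecular C3 benzylation of the hydroxypyranone.

Step 3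
Reactants: 4 6-[(E)-2-(4-benzyloxyphenyl)ethenyl]-4-hydroxy-2H-pyran-2-one; 5 methyl glyoxylate
Product: 7 methyl 2-{6-[(E)-2-(4-benzyloxyphenyl)ethenyl]-4-hydroxy-2-oxo-2H-pyran-3-yl}acetate, via alkylidenepyrandione 6 (not isolated)
Conditions: Hantzsch ester (diethyl 2,6-dimethyl-1,4-dihydropyridine-3,5-dicarboxylate, 1.1 equiv), L-proline (20 mol%), MeOH–CH2Cl2, 25 °C
Reagents that add atoms: none
Why: Knoevenagel condensation at the nucleophilic C3 gives the strongly electrophilic alkylidene 6, which should take up hydride from the dihydropyridine faster than it adds a second pyranone (organocatalytic three-component reductive alkylation of cyclic 1,3-dicarbonyl compounds).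

Step 4
Reactants: 7 methyl 2-{6-[(E)-2-(4-benzyloxyphenyl)ethenyl]-4-hydroxy-2-oxo-2H-pyran-3-yl}acetate; 8 [3,4-bis(benzyloxy)phenyl]methanol
Product: 9 methyl 2-{4-{[3,4-bis(benzyloxy)phenyl]methoxy}-6-[(E)-2-(4-benzyloxyphenyl)ethenyl]-2-oxo-2H-pyran-3-yl}acetate
Conditions: PPh3, DIAD, THF, 0 °C → rt
Reagents that add atoms: none
Why: Mitsunobu reaction, in which the acidic 4-hydroxypyranone (pKa about 5) is alkylated on O4 by the activated primary benzylic alcohol while the C3 substituent blocks C-alkylation.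

Step 5
Reactants: 9 methyl 2-{4-{[3,4-bis(benzyloxy)phenyl]methoxy}-6-[(E)-2-(4-benzyloxyphenyl)ethenyl]-2-oxo-2H-pyran-3-yl}acetate
Product: 10 methyl 2-diazo-2-{4-{[3,4-bis(benzyloxy)phenyl]methoxy}-6-[(E)-2-(4-benzyloxyphenyl)ethenyl]-2-oxo-2H-pyran-3-yl}acetate
Conditions: 4-acetamidobenzenesulfonyl azide (1.5 equiv), DBU (2 equiv), MeCN, 0 °C → rt
Reagents that add atoms: 4-acetamidobenzenesulfonyl azide, CC(=O)Nc1ccc(cc1)S(=O)(=O)N=[N+]=[N-]
Why: Regitz diazo transfer to an arylacetate-type CH2, as practised on 2-alkoxyphenylacetates; benzyl ethers, lactone and styryl group are inert to the amidine base and the sulfonyl azide.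

Step 6
Reactants: 10 methyl 2-diazo-2-{4-{[3,4-bis(benzyloxy)phenyl]methoxy}-6-[(E)-2-(4-benzyloxyphenyl)ethenyl]-2-oxo-2H-pyran-3-yl}acetate
Product: 12 methyl (2S,3S)-2-[3,4-bis(benzyloxy)phenyl]-6-[(E)-2-(4-benzyloxyphenyl)ethenyl]-4-oxo-2,3-dihydro-4H-furo[3,2-c]pyran-3-carboxylate, via cis-(2R,3S) ester 11 (not isolated)
Conditions: Rh2(S-PTTL)4 (dirhodium tetrakis[N-phthaloyl-(S)-tert-leucinate], 2 mol%), toluene–CH2Cl2, −60 °C; then CF3CO2H (10 equiv), 0 °C
Reagents that add atoms: none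
Why: Loss of N2 on the dirhodium tetracarboxylate gives a donor/acceptor carbenoid (donor: the enol-ether carbon C3a of ring A; acceptor: the ester) that inserts, in a concerted, hydride-transfer-like step, into the C–H bond of the OCH2Ar group, which is activated by the ether oxygen and the 3,4-dialkoxyarene. The closest known reaction is the Rh2(S-PTTL)4-catalysed cyclisation of methyl 2-(2-benzyloxyphenyl)-2-diazoacetates to cis-2-aryl-2,3-dihydrobenzofuran-3-carboxylates, with a 4-alkoxy-2-pyranone here taking the place of the benzene ring. Ring B closes by 1,5-C–H insertion through a five-membered transition state, forming C2–C3. C3 is fixed by the chiral phthalimido-carboxylate ligands, which select one face of the carbenoid, and C2 is formed cis to the ester under the same kinetic control (11). CF3CO2H then reversibly ionises the benzylic C2–O1 bond (the pyranone oxygen is a better leaving group than a phenoxide, the cation is 3,4-dialkoxybenzylic) and re-closure should place the aryl group trans to the ester, so C2 ends under thermodynamic substrate control while C3 is untouched, as in the known acid isomerisation of cis-2-aryl-2,3-dihydrobenzofurans. The step needs chemoselectivity for this one C–H bond, secured by the 1,5-geometry (attack on either ring A oxygen would give a four-membered ylide, and the only alkene is a remote, conjugated E-styryl group that such carbenoids cyclopropanate slowly), and it needs the acid stage to avoid E1 loss of the C3 proton, which low temperature and a non-basic medium favour.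

Step 7
Reactants: 12 methyl (2S,3S)-2-[3,4-bis(benzyloxy)phenyl]-6-[(E)-2-(4-benzyloxyphenyl)ethenyl]-4-oxo-2,3-dihydro-4H-furo[3,2-c]pyran-3-carboxylate
Product: 13 (2S,3S)-2-[3,4-bis(benzyloxy)phenyl]-6-[(E)-2-(4-benzyloxyphenyl)ethenyl]-4-oxo-2,3-dihydro-4H-furo[3,2-c]pyran-3-carboxylic acid
Conditions: Me3SnOH (5 equiv), 1,2-dichloroethane, 70 °C; then aq. HCl (0.1 M) wash
Reagents that add atoms: trimethyltin hydroxide, C[Sn](C)(C)O
Why: Tin-hydroxide cleavage of a methyl ester under nearly neutral conditions, a method chosen because it spares base-labile α-stereocentres, lactones and β-leaving groups; trans is in any case the more stable arrangement at C3.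

Step 8
Reactants: 13 (2S,3S)-2-[3,4-bis(benzyloxy)phenyl]-6-[(E)-2-(4-benzyloxyphenyl)ethenyl]-4-oxo-2,3-dihydro-4H-furo[3,2-c]pyran-3-carboxylic acid; 14 1-methoxy-1,3-bis(trimethylsilyloxy)buta-1,3-diene
Product: 16 methyl 5-[(2S,3S)-2-[3,4-bis(benzyloxy)phenyl]-6-[(E)-2-(4-benzyloxyphenyl)ethenyl]-4-oxo-2,3-dihydro-4H-furo[3,2-c]pyran-3-yl]-3,5-dioxopentanoate, via acid chloride 15 (not isolated)
Conditions: 1-chloro-N,N,2-trimethylprop-1-en-1-amine (1.2 equiv), CH2Cl2, 0 °C; then 14 (2 equiv), −78 °C → rt; aq. HCl (1 M)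
Reagents that add atoms: 1-chloro-N,N,2-trimethylprop-1-en-1-amine, CC(C)=C(Cl)N(C)C (supplies the chlorine of intermediate 15 only)
Why: The acid is converted into its chloride without base or HCl, and the terminal carbon of the bis(silyl) dienol ether is then C-acylated without Lewis acid or base (vinylogous Mukaiyama-type acylation giving a 3,5-dioxo ester), so the enolisable C3 centre never meets a base.

Step 9
Reactants: 16 methyl 5-[(2S,3S)-2-[3,4-bis(benzyloxy)phenyl]-6-[(E)-2-(4-benzyloxyphenyl)ethenyl]-4-oxo-2,3-dihydro-4H-furo[3,2-c]pyran-3-yl]-3,5-dioxopentanoate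
Product: 17 (2S,3S)-2-[3,4-bis(benzyloxy)phenyl]-6-[(E)-2-(4-benzyloxyphenyl)ethenyl]-3-(4-hydroxy-2-oxo-2H-pyran-6-yl)-2,3-dihydro-4H-furo[3,2-c]pyran-4-one
Conditions: DBU (1.1 equiv), THF, 0 °C → rt; then aq. HCl (1 M)
Reagents that add atoms: none
Why: Base-mediated lactonisation of a 3,5-dioxo ester, in which the enolate oxygen of the C5 ketone attacks the methyl ester to close ring C; DBU removes only the central, most acidic proton of the tricarbonyl chain, which keeps negative charge away from C3 of ring B.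

Step 10
Reactants: 17 (2S,3S)-2-[3,4-bis(benzyloxy)phenyl]-6-[(E)-2-(4-benzyloxyphenyl)ethenyl]-3-(4-hydroxy-2-oxo-2H-pyran-6-yl)-2,3-dihydro-4H-furo[3,2-c]pyran-4-one
Product: 18 (2S,3S)-2-(3,4-dihydroxyphenyl)-3-(4-hydroxy-2-oxo-2H-pyran-6-yl)-6-[(E)-2-(4-hydroxyphenyl)ethenyl]-2,3-dihydro-4H-furo[3,2-c]pyran-4-one (CNP0330607.1)
Conditions: BCl3 (10 equiv), pentamethylbenzene (10 equiv), CH2Cl2, −78 °C; then H2O
Reagents that add atoms: none
Why: Lewis-acid debenzylation of the three aryl benzyl ethers at low temperature with pentamethylbenzene as a non-basic cation scavenger, conditions that leave alkenes and lactones alone; hydrogenolysis is excluded by the styryl alkene.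

**Compound list**

1 | 4-hydroxy-6-methyl-2H-pyran-2-one | Cc1cc(O)cc(=O)o1 | starting material
2 | 4-(benzyloxy)benzaldehyde | O=Cc1ccc(OCc2ccccc2)cc1 | starting material
3 | 6-[2-(4-benzyloxyphenyl)-2-hydroxyethyl]-4-hydroxy-2H-pyran-2-one (racemic) | OC(Cc1cc(O)cc(=O)o1)c1ccc(OCc2ccccc2)cc1 | intermediate
4 | 6-[(E)-2-(4-benzyloxyphenyl)ethenyl]-4-hydroxy-2H-pyran-2-one | O=c1cc(O)cc(/C=C/c2ccc(OCc3ccccc3)cc2)o1 | intermediate
5 | methyl glyoxylate | COC(=O)C=O | starting material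
6 | methyl 2-{6-[(E)-2-(4-benzyloxyphenyl)ethenyl]-2,4-dioxo-2H-pyran-3(4H)-ylidene}acetate (exocyclic alkene geometry not defined) | COC(=O)C=C1C(=O)C=C(/C=C/c2ccc(OCc3ccccc3)cc2)OC1=O | intermediate (not isolated)
7 | methyl 2-{6-[(E)-2-(4-benzyloxyphenyl)ethenyl]-4-hydroxy-2-oxo-2H-pyran-3-yl}acetate | COC(=O)Cc1c(O)cc(/C=C/c2ccc(OCc3ccccc3)cc2)oc1=O | intermediate
8 | [3,4-bis(benzyloxy)phenyl]methanol | OCc1ccc(OCc2ccccc2)c(OCc2ccccc2)c1 | starting material
9 | methyl 2-{4-{[3,4-bis(benzyloxy)phenyl]methoxy}-6-[(E)-2-(4-benzyloxyphenyl)ethenyl]-2-oxo-2H-pyran-3-yl}acetate | COC(=O)Cc1c(OCc2ccc(OCc3ccccc3)c(OCc3ccccc3)c2)cc(/C=C/c2ccc(OCc3ccccc3)cc2)oc1=O | intermediate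
10 | methyl 2-diazo-2-{4-{[3,4-bis(benzyloxy)phenyl]methoxy}-6-[(E)-2-(4-benzyloxyphenyl)ethenyl]-2-oxo-2H-pyran-3-yl}acetate | COC(=O)C(=[N+]=[N-])c1c(OCc2ccc(OCc3ccccc3)c(OCc3ccccc3)c2)cc(/C=C/c2ccc(OCc3ccccc3)cc2)oc1=O | intermediate
11 | methyl (2R,3S)-2-[3,4-bis(benzyloxy)phenyl]-6-[(E)-2-(4-benzyloxyphenyl)ethenyl]-4-oxo-2,3-dihydro-4H-furo[3,2-c]pyran-3-carboxylate (cis) | COC(=O)[C@H]1c2c(cc(/C=C/c3ccc(OCc4ccccc4)cc3)oc2=O)O[C@H]1c1ccc(OCc2ccccc2)c(OCc2ccccc2)c1 | intermediate (not isolated)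
12 | methyl (2S,3S)-2-[3,4-bis(benzyloxy)phenyl]-6-[(E)-2-(4-benzyloxyphenyl)ethenyl]-4-oxo-2,3-dihydro-4H-furo[3,2-c]pyran-3-carboxylate (trans) | COC(=O)[C@H]1c2c(cc(/C=C/c3ccc(OCc4ccccc4)cc3)oc2=O)O[C@@H]1c1ccc(OCc2ccccc2)c(OCc2ccccc2)c1 | intermediate
13 | (2S,3S)-2-[3,4-bis(benzyloxy)phenyl]-6-[(E)-2-(4-benzyloxyphenyl)ethenyl]-4-oxo-2,3-dihydro-4H-furo[3,2-c]pyran-3-carboxylic acid | OC(=O)[C@H]1c2c(cc(/C=C/c3ccc(OCc4ccccc4)cc3)oc2=O)O[C@@H]1c1ccc(OCc2ccccc2)c(OCc2ccccc2)c1 | intermediate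
14 | 1-methoxy-1,3-bis(trimethylsilyloxy)buta-1,3-diene | COC(O[Si](C)(C)C)=CC(=C)O[Si](C)(C)C | starting material
15 | (2S,3S)-2-[3,4-bis(benzyloxy)phenyl]-6-[(E)-2-(4-benzyloxyphenyl)ethenyl]-4-oxo-2,3-dihydro-4H-furo[3,2-c]pyran-3-carbonyl chloride | ClC(=O)[C@H]1c2c(cc(/C=C/c3ccc(OCc4ccccc4)cc3)oc2=O)O[C@@H]1c1ccc(OCc2ccccc2)c(OCc2ccccc2)c1 | intermediate (not isolated)
16 | methyl 5-[(2S,3S)-2-[3,4-bis(benzyloxy)phenyl]-6-[(E)-2-(4-benzyloxyphenyl)ethenyl]-4-oxo-2,3-dihydro-4H-furo[3,2-c]pyran-3-yl]-3,5-dioxopentanoate | COC(=O)CC(=O)CC(=O)[C@H]1c2c(cc(/C=C/c3ccc(OCc4ccccc4)cc3)oc2=O)O[C@@H]1c1ccc(OCc2ccccc2)c(OCc2ccccc2)c1 | intermediate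
17 | (2S,3S)-2-[3,4-bis(benzyloxy)phenyl]-6-[(E)-2-(4-benzyloxyphenyl)ethenyl]-3-(4-hydroxy-2-oxo-2H-pyran-6-yl)-2,3-dihydro-4H-furo[3,2-c]pyran-4-one | O=c1cc(O)cc([C@H]2c3c(cc(/C=C/c4ccc(OCc5ccccc5)cc4)oc3=O)O[C@@H]2c2ccc(OCc3ccccc3)c(OCc3ccccc3)c2)o1 | intermediate
18 | (2S,3S)-2-(3,4-dihydroxyphenyl)-3-(4-hydroxy-2-oxo-2H-pyran-6-yl)-6-[(E)-2-(4-hydroxyphenyl)ethenyl]-2,3-dihydro-4H-furo[3,2-c]pyran-4-one | O=c1cc(O)cc([C@H]2c3c(cc(/C=C/c4ccc(O)cc4)oc3=O)O[C@@H]2c2ccc(O)c(O)c2)o1 | target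

**Step count and risks**

Total: 10 steps. Longest linear sequence: 10 steps (1 to 18, fully linear).

Steps most likely to fail:

Step 6. The pyranone donor is untried in this insertion, so enantiofacial control may be poor, the carbenoid may attack the tethered arene instead, or the acid equilibration may run on to E1 loss of the C3 proton and erase C3. The fallback closes ring B by an oxidative radical annulation instead and sets out from 4. Commercial 3,4-bis(benzyloxy)benzaldehyde is converted by Wittig reaction with Ph3P=CHCO2Me into methyl (E)-3-[3,4-bis(benzyloxy)phenyl]prop-2-enoate F1. Heating 4 with excess F1 and Mn(OAc)3·2H2O in AcOH at 60 °C should add the C3 radical of the hydroxypyranone to the ester-bearing alkene carbon, oxidise the resulting benzylic radical to the cation and close the ring through O4 in the trans sense. This gives the racemic trans ester, that is 12 together with methyl (2R,3R)-2-[3,4-bis(benzyloxy)phenyl]-6-[(E)-2-(4-benzyloxyphenyl)ethenyl]-4-oxo-2,3-dihydro-4H-furo[3,2-c]pyran-3-carboxylate F2. Preparative HPLC on a chiral stationary phase removes F2, and the route is rejoined at 12.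

Step 8. The neutral silyl diene may be too weak a nucleophile for the hindered, α-branched acid chloride, which could then drift to the ketene with loss of the C3 configuration, or be acylated on oxygen. The fallback uses a pre-formed lithium dienolate and a thermal ring closure and sets out from 13. Activation with 1,1'-carbonyldiimidazole gives the N-acylimidazole (2S,3S)-2-[3,4-bis(benzyloxy)phenyl]-6-[(E)-2-(4-benzyloxyphenyl)ethenyl]-3-(imidazol-1-ylcarbonyl)-2,3-dihydro-4H-furo[3,2-c]pyran-4-one F3, used without isolation. It is added at −78 °C to the lithium dienolate of commercial 2,2,6-trimethyl-4H-1,3-dioxin-4-one (LiHMDS, THF) and should give 6-{2-[(2S,3S)-2-[3,4-bis(benzyloxy)phenyl]-6-[(E)-2-(4-benzyloxyphenyl)ethenyl]-4-oxo-2,3-dihydro-4H-furo[3,2-c]pyran-3-yl]-2-oxoethyl}-2,2-dimethyl-4H-1,3-dioxin-4-one F4. Heating F4 in toluene at 110 °C expels acetone, and the acylketene 5-[(2S,3S)-2-[3,4-bis(benzyloxy)phenyl]-6-[(E)-2-(4-benzyloxyphenyl)ethenyl]-4-oxo-2,3-dihydro-4H-furo[3,2-c]pyran-3-yl]-3,5-dioxopent-1-en-1-one F5 is trapped by the enol of the neighbouring ketone. The route is rejoined at 17, and step 9 is bypassed as well.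

Step 5. The CH2 group of 9 is only cross-conjugated with the lactone carbonyl and sits on an electron-rich carbon, so deprotonation by DBU may be slow and the sulfonyl azide or the diazo product may decompose before transfer is complete. The fallback brings in the diazo ester by cross-coupling and sets out from 4. Iodination at C3 with N-iodosuccinimide (MeCN, rt) gives 6-[(E)-2-(4-benzyloxyphenyl)ethenyl]-4-hydroxy-3-iodo-2H-pyran-2-one F6. Mitsunobu etherification with 8 (PPh3, DIAD, THF) gives 4-{[3,4-bis(benzyloxy)phenyl]methoxy}-6-[(E)-2-(4-benzyloxyphenyl)ethenyl]-3-iodo-2H-pyran-2-one F7. Coupling of F7 with methyl diazoacetate F8 (prepared from glycine methyl ester hydrochloride and NaNO2) under Pd(PPh3)4, Ag2CO3 and Et3N in toluene at rt is the known coupling of aryl and vinyl iodides with diazoacetates that keeps the diazo group. The route is rejoined at 10, and steps 3 and 4 are bypassed.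

**Further compounds**

F1 | step 6 | methyl (E)-3-[3,4-bis(benzyloxy)phenyl]prop-2-enoate | COC(=O)/C=C/c1ccc(OCc2ccccc2)c(OCc2ccccc2)c1
F2 | step 6 | methyl (2R,3R)-2-[3,4-bis(benzyloxy)phenyl]-6-[(E)-2-(4-benzyloxyphenyl)ethenyl]-4-oxo-2,3-dihydro-4H-furo[3,2-c]pyran-3-carboxylate | COC(=O)[C@@H]1c2c(cc(/C=C/c3ccc(OCc4ccccc4)cc3)oc2=O)O[C@H]1c1ccc(OCc2ccccc2)c(OCc2ccccc2)c1
F3 | step 8 | (2S,3S)-2-[3,4-bis(benzyloxy)phenyl]-6-[(E)-2-(4-benzyloxyphenyl)ethenyl]-3-(imidazol-1-ylcarbonyl)-2,3-dihydro-4H-furo[3,2-c]pyran-4-one | O=C([C@H]1c2c(cc(/C=C/c3ccc(OCc4ccccc4)cc3)oc2=O)O[C@@H]1c1ccc(OCc2ccccc2)c(OCc2ccccc2)c1)n1ccnc1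
F4 | step 8 | 6-{2-[(2S,3S)-2-[3,4-bis(benzyloxy)phenyl]-6-[(E)-2-(4-benzyloxyphenyl)ethenyl]-4-oxo-2,3-dihydro-4H-furo[3,2-c]pyran-3-yl]-2-oxoethyl}-2,2-dimethyl-4H-1,3-dioxin-4-one | CC1(C)OC(=O)C=C(CC(=O)[C@H]2c3c(cc(/C=C/c4ccc(OCc5ccccc5)cc4)oc3=O)O[C@@H]2c2ccc(OCc3ccccc3)c(OCc3ccccc3)c2)O1
F5 | step 8 | 5-[(2S,3S)-2-[3,4-bis(benzyloxy)phenyl]-6-[(E)-2-(4-benzyloxyphenyl)ethenyl]-4-oxo-2,3-dihydro-4H-furo[3,2-c]pyran-3-yl]-3,5-dioxopent-1-en-1-one | O=C=CC(=O)CC(=O)[C@H]1c2c(cc(/C=C/c3ccc(OCc4ccccc4)cc3)oc2=O)O[C@@H]1c1ccc(OCc2ccccc2)c(OCc2ccccc2)c1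
F6 | step 5 | 6-[(E)-2-(4-benzyloxyphenyl)ethenyl]-4-hydroxy-3-iodo-2H-pyran-2-one | O=c1oc(/C=C/c2ccc(OCc3ccccc3)cc2)cc(O)c1I
F7 | step 5 | 4-{[3,4-bis(benzyloxy)phenyl]methoxy}-6-[(E)-2-(4-benzyloxyphenyl)ethenyl]-3-iodo-2H-pyran-2-one | O=c1oc(/C=C/c2ccc(OCc3ccccc3)cc2)cc(OCc2ccc(OCc3ccccc3)c(OCc3ccccc3)c2)c1I
F8 | step 5 | methyl diazoacetate | COC(=O)C=[N+]=[N-]
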